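**Retrosynthetic overview**
- Target ⇐ hydroxyl-directed epoxidation of the C1=C10 olefin, desilylation and C8 acylation of a ten-membered trienolide.
- Ten-membered carbocycle and cis-fused α-methylene-γ-lactone ⇐ one electrochemical chromium-catalysed ring-closing 2-(methoxycarbonyl)allylation (C6–C7 bond) of an acyclic Z-enal/allylic bromide.
- Allylic bromide ⇐ cross-metathesis on a vinyl carbinol; Z-enal, C14 alcohol and C8 alcohol ⇐ one iBu2AlH reduction of a Weinreb amide/E-alkylidene lactone.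
- C1=C10 ⇐ Horner–Wadsworth–Emmons union of a C1–C6 aldehyde (C3 from (S)-α-hydroxy-γ-butyrolactone) with a C7–C10/C14 phosphono lactone (C8 from (R)-5-(hydroxymethyl)dihydrofuran-2(3H)-one).
- Ring order: butenolide (temporary, fixes 4Z) and γ-lactone (temporary, fixes C1=C10 geometry) first, then macrocycle plus α-methylene lactone together, oxirane last.

Assumption: the SMILES is taken literally (cis-fused 6,12-lactone, 4Z olefin, cis-1,10-epoxide, (R)-2-methylbutanoate), germacrane numbering C1–C15 is used in the text, and the three chiral building blocks and methyl 2-(bromomethyl)acrylate are catalogue items.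

**Route**

Step 1
Reactants: 1 (S)-3-hydroxydihydrofuran-2(3H)-one
Product: 3 (S)-3-hydroxy-5-(triethylsilyloxy)pentan-2-one, via dihydroxy ketone 2 (not isolated)
Conditions: MeLi (2.1 equiv), THF, −78 °C; AcOH (2.1 equiv); then imidazole, Et3SiCl (1.05 equiv), −20 °C
Reagents that add atoms: methyllithium, [Li]C; chlorotriethylsilane, CC[Si](Cl)(CC)CC
Why: MeLi adds once to the lactone of the lithium alkoxide (the lithium hemiketal is stable at −78 °C; lactone-to-methyl-ketone addition) and the primary hydroxyl is then silylated selectively, the bought C3 stereocentre being untouched.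

Step 2
Reactants: 3 (S)-3-hydroxy-5-(triethylsilyloxy)pentan-2-one
Product: 4 (S)-4-methyl-5-[2-(triethylsilyloxy)ethyl]furan-2(5H)-one
Conditions: Ph3P=C=C=O (1.2 equiv), toluene, 90 °C
Reagents that add atoms: (triphenylphosphoranylidene)ketene, O=C=C=P(c1ccccc1)(c1ccccc1)c1ccccc1
Why: The Bestmann ylide acylates the α-hydroxyl and the ester ylide closes by intramolecular Wittig reaction on the ketone, so the new C4=C5 bond is necessarily cis inside the butenolide.

Step 3
Reactants: 4 (S)-4-methyl-5-[2-(triethylsilyloxy)ethyl]furan-2(5H)-one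
Product: 5 (2Z,4S)-4-hydroxy-N-methoxy-N,3-dimethyl-6-(triethylsilyloxy)hex-2-enamide
Conditions: MeNHOMe·HCl, Me3Al, CH2Cl2, 0 °C to rt; aq. potassium sodium tartrate, used crude
Reagents that add atoms: N,O-dimethylhydroxylamine hydrochloride, CNOC.Cl
Why: Weinreb aminolysis of the lactone with the aluminium amide is an acyl substitution that leaves the olefin alone, so the Z geometry is kept.

Step 4
Reactants: 5 (2Z,4S)-4-hydroxy-N-methoxy-N,3-dimethyl-6-(triethylsilyloxy)hex-2-enamide
Product: 6 (2Z,4S)-4-(tert-butyldimethylsilyloxy)-N-methoxy-N,3-dimethyl-6-(triethylsilyloxy)hex-2-enamide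
Conditions: TBSOTf, 2,6-lutidine, CH2Cl2, −78 to 0 °C
Reagents that add atoms: tert-butyldimethylsilyl trifluoromethanesulfonate, CC(C)(C)[Si](C)(C)OS(=O)(=O)C(F)(F)F
Why: Silyl triflate protection of the hindered allylic alcohol blocks relactonisation and later furan formation.

Step 5
Reactants: 6 (2Z,4S)-4-(tert-butyldimethylsilyloxy)-N-methoxy-N,3-dimethyl-6-(triethylsilyloxy)hex-2-enamide
Product: 7 (2Z,4S)-4-(tert-butyldimethylsilyloxy)-N-methoxy-N,3-dimethyl-6-oxohex-2-enamide
Conditions: (COCl)2, DMSO, CH2Cl2, −78 to −40 °C; Et3N, −78 to 0 °C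
Reagents that add atoms: none
Why: Under Swern conditions a primary triethylsilyl ether is cleaved and oxidised directly to the aldehyde, while the secondary TBS ether and the Weinreb amide survive.

Step 6
Reactants: 8 (R)-5-(hydroxymethyl)dihydrofuran-2(3H)-one
Product: 10 (R)-5-vinyldihydrofuran-2(3H)-one, via lactone aldehyde 9 (not isolated)
Conditions: (COCl)2, DMSO, Et3N, CH2Cl2, −78 °C; then Ph3P=CH2 [Ph3PCH3Br, KN(SiMe3)2], THF, −78 to 0 °C
Reagents that add atoms: methyltriphenylphosphonium bromide, C[P+](c1ccccc1)(c1ccccc1)c1ccccc1.[Br-]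
Why: Swern oxidation followed by Wittig methylenation in the same flask avoids isolating the epimerisable α-acyloxy aldehyde; the C8 stereocentre is bought.

Step 7
Reactants: 10 (R)-5-vinyldihydrofuran-2(3H)-one
Product: 12 diethyl [(5R)-2-oxo-5-vinyltetrahydrofuran-3-yl]phosphonate (C3 epimers), via enol phosphate 11 (not isolated)
Conditions: LiN(iPr)2 (2.2 equiv), ClP(O)(OEt)2 (1.1 equiv), THF, −78 °C to rt
Reagents that add atoms: diethyl chlorophosphate, CCOP(=O)(Cl)OCC
Why: The lactone enolate is O-phosphorylated and the second equivalent of amide base triggers the 1,3-phosphorus shift from oxygen to carbon (enol phosphate to β-keto phosphonate rearrangement).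

Step 8
Reactants: 7 (2Z,4S)-4-(tert-butyldimethylsilyloxy)-N-methoxy-N,3-dimethyl-6-oxohex-2-enamide; 12 diethyl [(5R)-2-oxo-5-vinyltetrahydrofuran-3-yl]phosphonate
Product: 13 E-alkylidene lactone (2Z,4S,6E)-4-(tert-butyldimethylsilyloxy)-N-methoxy-N,3-dimethyl-6-[(5R)-2-oxo-5-vinyldihydrofuran-3(2H)-ylidene]hex-2-enamide
Conditions: LiCl, DBU, MeCN, 0 °C to rt
Reagents that add atoms: none
Why: Horner–Wadsworth–Emmons olefination under Masamune–Roush conditions gives the E-alkylidene lactone (C2 trans to the carbonyl), which puts C2 and C9 cis as the target's cis-epoxide needs.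

Step 9
Reactants: 13 E-alkylidene lactone
Product: 14 (2Z,4S,6E,9R)-4-(tert-butyldimethylsilyloxy)-9-hydroxy-7-(hydroxymethyl)-3-methylundeca-2,6,10-trienal
Conditions: iBu2AlH (6 equiv), CH2Cl2, −78 to 0 °C; aq. potassium sodium tartrate
Reagents that add atoms: none
Why: Hydride reduction takes the alkylidene lactone to the C14/C8 diol but stops at the chelated aluminium hemiaminal of the Weinreb amide, which releases the Z-enal on work-up.

Step 10
Reactants: 14 (2Z,4S,6E,9R)-4-(tert-butyldimethylsilyloxy)-9-hydroxy-7-(hydroxymethyl)-3-methylundeca-2,6,10-trienal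
Product: 16 (2Z,4S,6E,9R)-4-(tert-butyldimethylsilyloxy)-7-[(tert-butyldimethylsilyloxy)methyl]-3-methyl-9-(triethylsilyloxy)undeca-2,6,10-trienal, via mono-TBS ether 15 (not isolated)
Conditions: TBSCl (1.05 equiv), imidazole, CH2Cl2, −20 °C; then Et3SiCl (1.3 equiv), 0 °C
Reagents that add atoms: tert-butylchlorodimethylsilane, CC(C)(C)[Si](C)(C)Cl; chlorotriethylsilane, CC[Si](Cl)(CC)CC
Why: Sequential silyl ether formation: the primary allylic hydroxyl reacts first, then the secondary hydroxyl takes the more labile TES group, which later forces lactonisation to O6 and can be removed alone.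

Step 11
Reactants: 16 bis-silylated vinyl enal; 17 methyl 2-(bromomethyl)acrylate
Product: 18 methyl (2Z,4R,6E,9S,10Z)-2-(bromomethyl)-9-(tert-butyldimethylsilyloxy)-6-[(tert-butyldimethylsilyloxy)methyl]-10-methyl-12-oxo-4-(triethylsilyloxy)dodeca-2,6,10-trienoate
Conditions: 17 (6 equiv), dichloro[1,3-bis(2,4,6-trimethylphenyl)imidazolidin-2-ylidene](2-isopropoxybenzylidene)ruthenium (second-generation Hoveyda–Grubbs catalyst, 10 mol %), CH2Cl2, 40 °C
Reagents that add atoms: none
Why: Olefin cross-metathesis engages only the monosubstituted alkene, and the thermodynamic trisubstituted product has C8 trans to the ester, i.e. the Z-bromide.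

Step 12
Reactants: 18 Z-enal allylic bromide
Product: 20 ten-membered cis-fused 6,12-olide (3-OTBS, 14-OTBS, 8-OTES; C3, C6, C7, C8 as in the target), via hydroxy ester 19 (not isolated)
Conditions: CrCl2 (20 mol %), Bu4NBF4, DMF, Al anode, Ni-foam cathode, undivided cell, constant current (2.2 F/mol), 18 added over 10 h (final 2 mM), 20 °C; aq. NaHCO3
Reagents that add atoms: none
Why: Proposed new method: an electroreductive chromium-catalysed intramolecular Nozaki–Hiyama 2-(methoxycarbonyl)allylation used as a ten-membered ring closure — divalent chromium made at the cathode turns the allylic bromide (through the allyl radical) into a Z-allylchromium kept at low stationary concentration, which adds to the enal through a chair Zimmerman–Traxler transition state with C8 axial (syn adduct, hence the cis-fused lactone and 6S), while the C8 stereocentre steers C7 (A(1,3) strain places H8 in the allyl plane and the aldehyde arrives anti to C9, on the side of the silyloxy group, giving 7S); aluminium ions from the anode free the alkoxide from chromium for turnover and the alkoxide lactonises; the closest known reactions are stoichiometric CrCl2 Barbier macrocyclisations to germacranolide rings and intermolecular electrochemical chromium-catalysed allylations and Nozaki–Hiyama–Kishi couplings.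

Step 13
Reactants: 20 ten-membered 6,12-olide (8-OTES)
Product: 21 8-hydroxy 6,12-olide (3-OTBS, 14-OTBS)
Conditions: PPTS (0.2 equiv), MeOH/CH2Cl2 (1:4), 0 °C
Reagents that add atoms: none
Why: Acid-catalysed methanolysis removes the secondary TES ether much faster than the two TBS ethers (selective silyl ether cleavage).

Step 14
Reactants: 21 8-hydroxy 6,12-olide; 22 (R)-2-methylbutanoic acid
Product: 23 8-O-[(R)-2-methylbutanoyl] 6,12-olide (3-OTBS, 14-OTBS)
Conditions: DCC, DMAP (cat.), CH2Cl2, 0 °C to rt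
Reagents that add atoms: none
Why: Steglich esterification of the only free hydroxyl; the side-chain stereocentre is bought and is not epimerised under these mild conditions.

Step 15
Reactants: 23 bis-TBS ester
Product: 24 (3S,6S,7R,8R)-3,14-dihydroxy-8-[(R)-2-methylbutanoyloxy]germacra-1(10),4,11(13)-trien-6,12-olide
Conditions: HF·pyridine, pyridine, THF, 0 °C to rt
Reagents that add atoms: none
Why: Buffered fluoride desilylation frees both allylic hydroxyls and leaves the lactone, ester and α-methylene group intact.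

Step 16
Reactants: 24 3,14-diol
Product: 25 CNP0356520.2
Conditions: VO(acac)2 (5 mol %), tBuOOH (1.1 equiv, in decane), CH2Cl2, 0 °C
Reagents that add atoms: tert-butyl hydroperoxide, CC(C)(C)OO
Why: Hydroxyl-directed vanadium-catalysed epoxidation: the C14 allylic alcohol activates C1=C10, the homoallylic C3 hydroxyl on the same vanadium delivers oxygen syn to itself (1,3-syn, giving 1R,10R), and C4=C5 is deactivated by the allylic lactone oxygen.

**Compound list**
1 | (S)-3-hydroxydihydrofuran-2(3H)-one | O[C@H]1CCOC1=O | starting material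
2 | (S)-3,5-dihydroxypentan-2-one | CC(=O)[C@@H](O)CCO | intermediate
3 | (S)-3-hydroxy-5-(triethylsilyloxy)pentan-2-one | CC(=O)[C@@H](O)CCO[Si](CC)(CC)CC | intermediate
4 | (S)-4-methyl-5-[2-(triethylsilyloxy)ethyl]furan-2(5H)-one | CC1=CC(=O)O[C@H]1CCO[Si](CC)(CC)CC | intermediate
5 | (2Z,4S)-4-hydroxy-N-methoxy-N,3-dimethyl-6-(triethylsilyloxy)hex-2-enamide | CON(C)C(=O)/C=C(/C)[C@@H](O)CCO[Si](CC)(CC)CC | intermediate
6 | (2Z,4S)-4-(tert-butyldimethylsilyloxy)-N-methoxy-N,3-dimethyl-6-(triethylsilyloxy)hex-2-enamide | CON(C)C(=O)/C=C(/C)[C@@H](O[Si](C)(C)C(C)(C)C)CCO[Si](CC)(CC)CC | intermediate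
7 | (2Z,4S)-4-(tert-butyldimethylsilyloxy)-N-methoxy-N,3-dimethyl-6-oxohex-2-enamide | CON(C)C(=O)/C=C(/C)[C@@H](O[Si](C)(C)C(C)(C)C)CC=O | intermediate
8 | (R)-5-(hydroxymethyl)dihydrofuran-2(3H)-one | O=C1CC[C@H](CO)O1 | starting material
9 | (R)-5-oxotetrahydrofuran-2-carbaldehyde | O=C1CC[C@H](C=O)O1 | intermediate
10 | (R)-5-vinyldihydrofuran-2(3H)-one | O=C1CC[C@H](C=C)O1 | intermediate
11 | diethyl [(5R)-5-vinyl-4,5-dihydrofuran-2-yl] phosphate | CCOP(=O)(OCC)OC1=CC[C@H](C=C)O1 | intermediate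
12 | diethyl [(5R)-2-oxo-5-vinyltetrahydrofuran-3-yl]phosphonate (C3 epimers) | CCOP(=O)(OCC)C1C[C@H](C=C)OC1=O | intermediate
13 | (2Z,4S,6E)-4-(tert-butyldimethylsilyloxy)-N-methoxy-N,3-dimethyl-6-[(5R)-2-oxo-5-vinyldihydrofuran-3(2H)-ylidene]hex-2-enamide | CON(C)C(=O)/C=C(/C)[C@@H](O[Si](C)(C)C(C)(C)C)C/C=C1\C[C@H](C=C)OC1=O | intermediate
14 | (2Z,4S,6E,9R)-4-(tert-butyldimethylsilyloxy)-9-hydroxy-7-(hydroxymethyl)-3-methylundeca-2,6,10-trienal | O=C/C=C(/C)[C@@H](O[Si](C)(C)C(C)(C)C)C/C=C(/CO)C[C@@H](O)C=C | intermediate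
15 | (2Z,4S,6E,9R)-4-(tert-butyldimethylsilyloxy)-7-[(tert-butyldimethylsilyloxy)methyl]-9-hydroxy-3-methylundeca-2,6,10-trienal | O=C/C=C(/C)[C@@H](O[Si](C)(C)C(C)(C)C)C/C=C(/CO[Si](C)(C)C(C)(C)C)C[C@@H](O)C=C | intermediate
16 | (2Z,4S,6E,9R)-4-(tert-butyldimethylsilyloxy)-7-[(tert-butyldimethylsilyloxy)methyl]-3-methyl-9-(triethylsilyloxy)undeca-2,6,10-trienal | O=C/C=C(/C)[C@@H](O[Si](C)(C)C(C)(C)C)C/C=C(/CO[Si](C)(C)C(C)(C)C)C[C@@H](O[Si](CC)(CC)CC)C=C | intermediate
17 | methyl 2-(bromomethyl)acrylate | C=C(CBr)C(=O)OC | starting material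
18 | methyl (2Z,4R,6E,9S,10Z)-2-(bromomethyl)-9-(tert-butyldimethylsilyloxy)-6-[(tert-butyldimethylsilyloxy)methyl]-10-methyl-12-oxo-4-(triethylsilyloxy)dodeca-2,6,10-trienoate | O=C/C=C(/C)[C@@H](O[Si](C)(C)C(C)(C)C)C/C=C(/CO[Si](C)(C)C(C)(C)C)C[C@@H](O[Si](CC)(CC)CC)/C=C(\CBr)C(=O)OC | intermediate
19 | methyl 2-[ten-membered ring]acrylate: 6-hydroxy, 3-OTBS, 14-OTBS, 8-OTES, 4Z, C2/C9 cis on C1=C10, stereocentres as in the target | COC(=O)C(=C)[C@H]1[C@@H](O)/C=C(/C)[C@@H](O[Si](C)(C)C(C)(C)C)C/C=C(/CO[Si](C)(C)C(C)(C)C)C[C@H]1O[Si](CC)(CC)CC | intermediate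
20 | 3,14-bis(tert-butyldimethylsilyloxy)-8-(triethylsilyloxy)germacra-1(10),4,11(13)-trien-6,12-olide: cis-fused lactone, 4Z, C2/C9 cis on C1=C10, C3, C6, C7, C8 as in the target | C=C1C(=O)O[C@H]2/C=C(/C)[C@@H](O[Si](C)(C)C(C)(C)C)C/C=C(/CO[Si](C)(C)C(C)(C)C)C[C@@H](O[Si](CC)(CC)CC)[C@@H]12 | intermediate
21 | (3S,6S,7R,8R)-3,14-bis(tert-butyldimethylsilyloxy)-8-hydroxygermacra-1(10),4,11(13)-trien-6,12-olide (4Z, C2/C9 cis) | C=C1C(=O)O[C@H]2/C=C(/C)[C@@H](O[Si](C)(C)C(C)(C)C)C/C=C(/CO[Si](C)(C)C(C)(C)C)C[C@@H](O)[C@@H]12 | intermediate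
22 | (R)-2-methylbutanoic acid | CC[C@@H](C)C(=O)O | starting material
23 | (3S,6S,7R,8R)-3,14-bis(tert-butyldimethylsilyloxy)-8-[(R)-2-methylbutanoyloxy]germacra-1(10),4,11(13)-trien-6,12-olide (4Z, C2/C9 cis) | C=C1C(=O)O[C@H]2/C=C(/C)[C@@H](O[Si](C)(C)C(C)(C)C)C/C=C(/CO[Si](C)(C)C(C)(C)C)C[C@@H](OC(=O)[C@H](C)CC)[C@@H]12 | intermediate
24 | (3S,6S,7R,8R)-3,14-dihydroxy-8-[(R)-2-methylbutanoyloxy]germacra-1(10),4,11(13)-trien-6,12-olide (4Z, C2/C9 cis) | C=C1C(=O)O[C@H]2/C=C(/C)[C@@H](O)C/C=C(/CO)C[C@@H](OC(=O)[C@H](C)CC)[C@@H]12 | intermediate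
25 | CNP0356520.2, (1R,3S,6S,7R,8R,10R,4Z)-1,10-epoxy-3,14-dihydroxy-8-[(R)-2-methylbutanoyloxy]germacra-4,11(13)-dien-6,12-olide | C=C1C(=O)O[C@H]2/C=C(/C)[C@@H](O)C[C@H]3O[C@@]3(CO)C[C@@H](OC(=O)[C@H](C)CC)[C@@H]12 | target

**Totals and risks**

Total step count: 16. Longest linear sequence: 14 steps (steps 1–5, then 8–16).

Steps most likely to fail:

Step 12 (the new ring closure). Possible failures are oligomerisation, simple reduction of the bromide, loss of the Z-allyl geometry (trans-lactone) or the wrong C7 face. Fallback, from 18 back to 20: borylation of the allylic bromide with B2pin2 and catalytic Pd2(dba)3 (toluene, 40 °C) gives the 2-(methoxycarbonyl)allylboronate F9. Heating F9 at high dilution (toluene, 80 °C, 1 mM) effects a thermal intramolecular allylboration through the same chair arrangement. Hydrolytic work-up gives hydroxy ester 19, which lactonises to 20.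

Step 11 (cross-metathesis of a hindered allylic silyl ether with a 1,1-disubstituted acrylate). Fallback, from 8 back to 18, building the bromide by Morita–Baylis–Hillman chemistry instead of metathesis:
- 8 is protected with 4-methoxybenzyl trichloroacetimidate (cat. CSA) to give ether F1.
- Phosphorylation as in step 7 gives phosphonate F2.
- Olefination with 7 as in step 8 gives alkylidene lactone F3.
- iBu2AlH as in step 9 gives enal diol F4.
- TBSCl then Et3SiCl as in step 10 gives bis-silyl ether F5.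
- DDQ (pH 7 buffer) frees primary alcohol F6.
- Dess–Martin periodinane gives α-silyloxy aldehyde F7.
- DABCO and methyl acrylate give Baylis–Hillman adduct F8; the hindered β,β-disubstituted enal does not compete.
- NBS/Me2S converts F8 by SN2' displacement into the Z-bromide 18.

Step 16 (final epoxidation). Possible failures are competing C3-hydroxyl-directed attack on C4=C5 or the wrong face. Fallback, from 23 back to 25: brief HF·pyridine/pyridine at 0 °C removes only the primary allylic TBS group to give allylic alcohol F10. VO(acac)2/tBuOOH, now directed by the C14 hydroxyl alone, gives epoxy alcohol F11. HF·pyridine then removes the C3 silyl ether to give 25.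

Further compounds
F1 | step 11 | (R)-5-[(4-methoxybenzyloxy)methyl]dihydrofuran-2(3H)-one | O=C1CC[C@H](COCc2ccc(OC)cc2)O1
F2 | step 11 | diethyl [(5R)-5-[(4-methoxybenzyloxy)methyl]-2-oxotetrahydrofuran-3-yl]phosphonate | CCOP(=O)(OCC)C1C[C@H](COCc2ccc(OC)cc2)OC1=O
F3 | step 11 | E-alkylidene lactone, 4-methoxybenzyloxymethyl analogue of 13 | CON(C)C(=O)/C=C(/C)[C@@H](O[Si](C)(C)C(C)(C)C)C/C=C1\C[C@H](COCc2ccc(OC)cc2)OC1=O
F4 | step 11 | Z-enal diol with C7 4-methoxybenzyl ether | O=C/C=C(/C)[C@@H](O[Si](C)(C)C(C)(C)C)C/C=C(/CO)C[C@@H](O)COCc1ccc(OC)cc1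
F5 | step 11 | 14-OTBS, 8-OTES enal with C7 4-methoxybenzyl ether | O=C/C=C(/C)[C@@H](O[Si](C)(C)C(C)(C)C)C/C=C(/CO[Si](C)(C)C(C)(C)C)C[C@@H](O[Si](CC)(CC)CC)COCc1ccc(OC)cc1
F6 | step 11 | 14-OTBS, 8-OTES enal with free C7 primary alcohol | O=C/C=C(/C)[C@@H](O[Si](C)(C)C(C)(C)C)C/C=C(/CO[Si](C)(C)C(C)(C)C)C[C@@H](O[Si](CC)(CC)CC)CO
F7 | step 11 | 14-OTBS, 8-OTES enal with C7 aldehyde | O=C/C=C(/C)[C@@H](O[Si](C)(C)C(C)(C)C)C/C=C(/CO[Si](C)(C)C(C)(C)C)C[C@@H](O[Si](CC)(CC)CC)C=O
F8 | step 11 | Morita–Baylis–Hillman adduct (C7 epimers) | O=C/C=C(/C)[C@@H](O[Si](C)(C)C(C)(C)C)C/C=C(/CO[Si](C)(C)C(C)(C)C)C[C@@H](O[Si](CC)(CC)CC)C(O)C(=C)C(=O)OC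
F9 | step 12 | pinacol allylboronate corresponding to bromide 18 | O=C/C=C(/C)[C@@H](O[Si](C)(C)C(C)(C)C)C/C=C(/CO[Si](C)(C)C(C)(C)C)C[C@@H](O[Si](CC)(CC)CC)/C=C(\CB1OC(C)(C)C(C)(C)O1)C(=O)OC
F10 | step 16 | 3-OTBS 14-hydroxy ester (mono-desilylated 23) | C=C1C(=O)O[C@H]2/C=C(/C)[C@@H](O[Si](C)(C)C(C)(C)C)C/C=C(/CO)C[C@@H](OC(=O)[C@H](C)CC)[C@@H]12
F11 | step 16 | 3-O-TBS ether of the target | C=C1C(=O)O[C@H]2/C=C(/C)[C@@H](O[Si](C)(C)C(C)(C)C)C[C@H]3O[C@@]3(CO)C[C@@H](OC(=O)[C@H](C)CC)[C@@H]12
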